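**Retrosynthetic overview**
- The C40 polyene is cut at the 11,12 and 11′,12′ double bonds: two Wittig reactions join one C15 phosphonium salt, a C10 dialdehyde and the same C15 salt again; the sulfate is put on the C25 apo-aldehyde between the two couplings.
- The C15 salt comes from a single ring ester by enol triflate/methyl coupling, reduction/oxidation, Horner–Wadsworth–Emmons olefination, vinyl Grignard addition and PPh3·HBr.
- The two cyclohexene rings are the only rings; one ring-forming step serves both. It is a formal [3+3] annulation of Chan's diene with (R)-3,3-dimethyloxirane-2-carbaldehyde that makes the C4–C3 bond (CH2 to CHOH) and the C6–C1 bond (chain-bearing carbon to CMe2) in one operation.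
- Enabling feature (carotenoid numbering within each six-membered ring): quaternary C1 with its two methyls, carbinol C2 and carbinol C3 are the imprint of a ring-opened trisubstituted epoxy aldehyde (1,3-dielectrophile), and C4–C5(CH3)=C6–C7 is a masked acetoacetate (1,3-dinucleophile, C5 arriving as a ketone).
- C2 is set by Sharpless epoxidation of prenol and C3 by chelation-controlled aldol addition inside the key step; release of oxirane strain drives the ring closure that forms the quaternary carbon.

Key step: step 3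

Assumption: the neutral hydrogen sulfate drawn is taken as the target; it is made and purified as its sodium salt and protonated in the last step, and Chan's diene and (2E,4E,6E)-2,7-dimethylocta-2,4,6-trienedial are taken as purchasable.

**Step 1**
Reactants: 1 3-methylbut-2-en-1-ol (prenol)
Product: 2 [(2S)-3,3-dimethyloxiran-2-yl]methanol
Conditions: Ti(OiPr)4 (cat.), L-(+)-diisopropyl tartrate (cat.), t-BuOOH, 4 Å MS, CH2Cl2, −20 °C; non-aqueous work-up, distillation
Reagents that add atoms: tert-butyl hydroperoxide, CC(C)(C)OO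
Why: Sharpless asymmetric epoxidation of an allylic alcohol; the L-(+)-tartrate complex should deliver oxygen to the face that gives the (S)-epoxy alcohol, and this centre becomes the carbinol carbon next to the quaternary carbon in both rings.

**Step 2**
Reactants: 2 [(2S)-3,3-dimethyloxiran-2-yl]methanol
Product: 3 (2R)-3,3-dimethyloxirane-2-carbaldehyde
Conditions: TEMPO (cat.), PhI(OAc)2, CH2Cl2, rt; used as a dried CH2Cl2 solution
Reagents that add atoms: none
Why: TEMPO/PhI(OAc)2 oxidation of a primary alcohol stops at the aldehyde under non-basic conditions, so the oxirane and its stereocentre should survive (S becomes R only through the CIP priorities).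

**Step 3**
Reactants: 3 (2R)-3,3-dimethyloxirane-2-carbaldehyde; 4 1-methoxy-1,3-bis(trimethylsilyloxy)buta-1,3-diene (Chan's diene)
Product: 6 methyl (4R,5R)-4,5-dihydroxy-6,6-dimethyl-2-oxocyclohexane-1-carboxylate, via trichlorostannyl aldolate 5 (not isolated)
Conditions: SnCl4 (1.2 equiv), CH2Cl2, −78 °C, 3 then 4; −78 → 0 °C; pH 7 buffer, then citric acid, THF/H2O, 0 °C
Reagents that add atoms: none
Why: Proposed new method: SnCl4 should bind the aldehyde and oxirane oxygens of 3 as a five-membered chelate, the terminal carbon of 4 then adds to the aldehyde in a vinylogous Mukaiyama aldol reaction (first C–C bond, aldolate 5), and the tin-bound 2,3-epoxy alkoxide is opened at its tertiary carbon by the central carbon of the remaining silyl enol ether (second C–C bond); the closest known reaction types are the formal [3+3] cyclization of 1,3-bis(silyloxy)-1,3-dienes with 1,3-dielectrophiles and the SnCl4-mediated epoxide-opening cyclization of 6,7-epoxy-3-oxo esters to 5-hydroxy-6,6-dimethyl-2-oxocyclohexanecarboxylates. The cyclohexane ring closes by a 6-(enolexo)-endo-tet opening of the oxirane at the carbon that carries the two methyl groups. The carbinol centre next to the quaternary carbon comes unchanged from 3 because its C–O bond is never broken, and the second carbinol centre is set in the aldol stage by Cram chelate control: attack on the chelated aldehyde from the face away from the CMe2 carbon gives the threo epoxy alcohol and hence the trans-diol. Chemoselectivity (aldehyde before oxirane) rests on the higher electrophilicity of the chelated aldehyde at −78 °C, and regioselectivity of ring opening (six-membered ring at the tertiary carbon, not five-membered at the secondary one) on the cation-stabilising gem-dimethyl group and on alkoxide-directed activation of the distal C–O bond. C-alkylation is expected over O-alkylation because a tertiary enol ether formed by O-attack would re-ionise under SnCl4 and funnel to the β-keto ester.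

**Step 4**
Reactants: 6 methyl (4R,5R)-4,5-dihydroxy-6,6-dimethyl-2-oxocyclohexane-1-carboxylate
Product: 7 methyl (3aR,7aR)-2,2,4,4-tetramethyl-6-oxohexahydro-1,3-benzodioxole-5-carboxylate (acetonide of 6)
Conditions: Me2C(OMe)2, PPTS (cat.), CH2Cl2, rt
Reagents that add atoms: 2,2-dimethoxypropane, COC(C)(C)OC
Why: acid-catalysed transacetalization ties the trans-diol into a dioxolane, and PPTS is mild enough to spare the β-hydroxy ketone from dehydration.

**Step 5**
Reactants: 7 acetonide keto ester
Product: 8 methyl (3aR,7aR)-2,2,4,4-tetramethyl-6-(trifluoromethylsulfonyloxy)-3a,4,7,7a-tetrahydro-1,3-benzodioxole-5-carboxylate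
Conditions: Tf2O, iPr2NEt, CH2Cl2, −78 °C
Reagents that add atoms: trifluoromethanesulfonic anhydride, FC(F)(F)S(=O)(=O)OS(=O)(=O)C(F)(F)F
Why: enol triflate formation from a cyclic β-keto ester; enolization goes to the doubly activated carbon, which fixes the future ring double bond between the ester-bearing carbon and the former ketone carbon.

**Step 6**
Reactants: 8 enol triflate
Product: 9 methyl (3aR,7aR)-2,2,4,4,6-pentamethyl-3a,4,7,7a-tetrahydro-1,3-benzodioxole-5-carboxylate
Conditions: MeMgBr, Fe(acac)3 (5 mol%), THF/NMP, −30 °C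
Reagents that add atoms: methylmagnesium bromide, C[Mg]Br
Why: iron-catalysed Kumada-type cross-coupling of an alkenyl triflate with a methyl Grignard reagent is fast at low temperature and tolerates esters, so it should install the ring methyl group on the tetrasubstituted alkene.

**Step 7**
Reactants: 9 methyl ester
Product: 10 [(3aR,7aR)-2,2,4,4,6-pentamethyl-3a,4,7,7a-tetrahydro-1,3-benzodioxol-5-yl]methanol
Conditions: iBu2AlH (2.5 equiv), CH2Cl2, −78 → 0 °C; aq. potassium sodium tartrate
Reagents that add atoms: none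
Why: hydride reduction of the conjugated ester to the allylic alcohol; the acetonide and the tetrasubstituted alkene are inert.

**Step 8**
Reactants: 10 allylic alcohol
Product: 11 (3aR,7aR)-2,2,4,4,6-pentamethyl-3a,4,7,7a-tetrahydro-1,3-benzodioxole-5-carbaldehyde
Conditions: MnO2 (activated, excess), CH2Cl2, rt
Reagents that add atoms: none
Why: MnO2 oxidises allylic alcohols selectively to enals and leaves the acetonide untouched.

**Step 9**
Reactants: 11 enal
Product: 12 (3E)-4-[(3aR,7aR)-2,2,4,4,6-pentamethyl-3a,4,7,7a-tetrahydro-1,3-benzodioxol-5-yl]but-3-en-2-one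
Conditions: (MeO)2P(O)CH2C(O)CH3, NaH, THF, 0 °C → reflux
Reagents that add atoms: dimethyl (2-oxopropyl)phosphonate, COP(=O)(CC(C)=O)OC
Why: Horner–Wadsworth–Emmons olefination with a stabilised β-keto phosphonate should give the (E)-enone of the β-ionone type.

**Step 10**
Reactants: 12 enone
Product: 13 (1E)-3-methyl-1-[(3aR,7aR)-2,2,4,4,6-pentamethyl-3a,4,7,7a-tetrahydro-1,3-benzodioxol-5-yl]penta-1,4-dien-3-ol (both epimers at the new carbinol)
Conditions: CH2=CHMgBr, THF, −20 → 0 °C; aq. NH4Cl
Reagents that add atoms: vinylmagnesium bromide, C=C[Mg]Br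
Why: Grignard 1,2-addition to the methyl ketone as in vinyl-β-ionol preparation; the new carbinol centre is not controlled and is destroyed in step 11.

**Step 11**
Reactants: 13 vinyl carbinol
Product: 14 [(2E,4E)-5-[(4R,5R)-4,5-dihydroxy-2,6,6-trimethylcyclohex-1-en-1-yl]-3-methylpenta-2,4-dien-1-yl]triphenylphosphonium bromide
Conditions: PPh3·HBr, MeOH, rt; crystallisation
Reagents that add atoms: triphenylphosphine hydrobromide, [PH+](c1ccccc1)(c1ccccc1)c1ccccc1.[Br-]
Why: HBr ionises the tertiary bis-allylic alcohol and PPh3 captures the pentadienyl cation at the primary terminus (allylic transposition) to give the (2E,4E) salt, while the acid and the water released cleave the strained trans-fused acetonide.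

**Step 12**
Reactants: 14 C15 phosphonium bromide; 15 (2E,4E,6E)-2,7-dimethylocta-2,4,6-trienedial (3 equiv)
Product: 16 (2R,3R)-2,3-dihydroxy-12′-apo-β-caroten-12′-al (all-E C25 aldehyde)
Conditions: NaOMe, MeOH/CH2Cl2, 0 °C → rt, slow addition of 14, dark, Ar; then EtOH, 70 °C (Z→E)
Reagents that add atoms: none
Why: Wittig reaction of the allylic ylide with one aldehyde of the excess symmetrical dialdehyde; free hydroxyls are tolerated and the new 11,12 double bond should equilibrate to E on heating.

**Step 13**
Reactants: 16 C25 diol aldehyde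
Product: 17 sodium (2R,3R)-2-hydroxy-12′-oxo-12′-apo-β-caroten-3-yl sulfate
Conditions: SO3·pyridine (1.2 equiv), pyridine, 0 °C → rt, dark; aq. NaHCO3; C18 chromatography
Reagents that add atoms: sulfur trioxide–pyridine complex, [O-]S(=O)(=O)[n+]1ccccc1; sodium hydrogen carbonate, [Na+].OC([O-])=O
Why: O-sulfation should take the secondary 3-hydroxyl, because the 2-hydroxyl is neopentyl-type next to the gem-dimethyl carbon and the first sulfate anion disfavours a second sulfation beside it.

**Step 14**
Reactants: 17 C25 aldehyde sulfate sodium salt; 14 C15 phosphonium bromide (1.3 equiv)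
Product: 18 sodium (2R,3R,2′R,3′R)-2,2′,3′-trihydroxy-β,β-caroten-3-yl sulfate (all-E)
Conditions: NaOMe, MeOH/CH2Cl2, 0 °C → rt, dark, Ar; then EtOH, 60 °C (Z→E); C18 chromatography
Reagents that add atoms: none
Why: second Wittig reaction forms the 11′,12′ double bond; the sulfate monoester anion is inert to methoxide and ylide, and the Z isomer should isomerise thermally to all-E.

**Step 15**
Reactants: 18 sodium salt
Product: 19 (2R,3R,2′R,3′R)-β,β-carotene-2,3,2′,3′-tetrol 3-(hydrogen sulfate), the target
Conditions: HCl (1.00 equiv, 0.1 M in MeOH), CH2Cl2/MeOH, −20 °C, dark; NaCl filtered off, cold evaporation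
Reagents that add atoms: none
Why: proton exchange of the alkyl sulfate salt with one equivalent of strong acid, with NaCl precipitating from the CH2Cl2-rich medium; cold and dark handling should limit acid-induced damage to the polyene.

**Compound list**
1 | 3-methylbut-2-en-1-ol | CC(C)=CCO | starting material
2 | [(2S)-3,3-dimethyloxiran-2-yl]methanol | CC1(C)[C@@H](O1)CO | intermediate
3 | (2R)-3,3-dimethyloxirane-2-carbaldehyde | CC1(C)[C@@H](O1)C=O | intermediate
4 | 1-methoxy-1,3-bis(trimethylsilyloxy)buta-1,3-diene (Chan's diene) | COC(O[Si](C)(C)C)=CC(=C)O[Si](C)(C)C | starting material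
5 | trichlorostannyl aldolate: methyl (5R)-5-[(2S)-3,3-dimethyloxiran-2-yl]-3-oxo-5-(trichlorostannyloxy)pentanoate as its ester trimethylsilyl ketene acetal | COC(O[Si](C)(C)C)=CC(=O)C[C@@H](O[Sn](Cl)(Cl)Cl)[C@@H]1OC1(C)C | intermediate (not isolated)
6 | methyl (4R,5R)-4,5-dihydroxy-6,6-dimethyl-2-oxocyclohexane-1-carboxylate (keto–enol mixture, ester-bearing carbon not defined) | O=C1C(C(=O)OC)C(C)(C)[C@@H](O)[C@H](O)C1 | intermediate
7 | methyl (3aR,7aR)-2,2,4,4-tetramethyl-6-oxohexahydro-1,3-benzodioxole-5-carboxylate | O=C1C(C(=O)OC)C(C)(C)[C@@H](O2)[C@H](OC2(C)C)C1 | intermediate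
8 | methyl (3aR,7aR)-2,2,4,4-tetramethyl-6-(trifluoromethylsulfonyloxy)-3a,4,7,7a-tetrahydro-1,3-benzodioxole-5-carboxylate | FC(F)(F)S(=O)(=O)OC1=C(C(=O)OC)C(C)(C)[C@@H](O2)[C@H](OC2(C)C)C1 | intermediate
9 | methyl (3aR,7aR)-2,2,4,4,6-pentamethyl-3a,4,7,7a-tetrahydro-1,3-benzodioxole-5-carboxylate | CC1=C(C(=O)OC)C(C)(C)[C@@H](O2)[C@H](OC2(C)C)C1 | intermediate
10 | [(3aR,7aR)-2,2,4,4,6-pentamethyl-3a,4,7,7a-tetrahydro-1,3-benzodioxol-5-yl]methanol | CC1=C(CO)C(C)(C)[C@@H](O2)[C@H](OC2(C)C)C1 | intermediate
11 | (3aR,7aR)-2,2,4,4,6-pentamethyl-3a,4,7,7a-tetrahydro-1,3-benzodioxole-5-carbaldehyde | CC1=C(C=O)C(C)(C)[C@@H](O2)[C@H](OC2(C)C)C1 | intermediate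
12 | (3E)-4-[(3aR,7aR)-2,2,4,4,6-pentamethyl-3a,4,7,7a-tetrahydro-1,3-benzodioxol-5-yl]but-3-en-2-one | CC1=C(/C=C/C(C)=O)C(C)(C)[C@@H](O2)[C@H](OC2(C)C)C1 | intermediate
13 | (1E)-3-methyl-1-[(3aR,7aR)-2,2,4,4,6-pentamethyl-3a,4,7,7a-tetrahydro-1,3-benzodioxol-5-yl]penta-1,4-dien-3-ol (carbinol epimers) | CC1=C(/C=C/C(C)(O)C=C)C(C)(C)[C@@H](O2)[C@H](OC2(C)C)C1 | intermediate
14 | [(2E,4E)-5-[(4R,5R)-4,5-dihydroxy-2,6,6-trimethylcyclohex-1-en-1-yl]-3-methylpenta-2,4-dien-1-yl]triphenylphosphonium bromide | CC1=C(/C=C/C(C)=C/C[P+](c2ccccc2)(c2ccccc2)c2ccccc2)C(C)(C)[C@@H](O)[C@H](O)C1.[Br-] | intermediate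
15 | (2E,4E,6E)-2,7-dimethylocta-2,4,6-trienedial | O=C/C(C)=C/C=C/C=C(C)/C=O | starting material
16 | (2R,3R)-2,3-dihydroxy-12′-apo-β-caroten-12′-al | CC1=C(/C=C/C(C)=C/C=C/C(C)=C/C=C/C=C(C)/C=O)C(C)(C)[C@@H](O)[C@H](O)C1 | intermediate
17 | sodium (2R,3R)-2-hydroxy-12′-oxo-12′-apo-β-caroten-3-yl sulfate | CC1=C(/C=C/C(C)=C/C=C/C(C)=C/C=C/C=C(C)/C=O)C(C)(C)[C@@H](O)[C@H](OS(=O)(=O)[O-])C1.[Na+] | intermediate
18 | sodium (2R,3R,2′R,3′R)-2,2′,3′-trihydroxy-β,β-caroten-3-yl sulfate | CC1=C(/C=C/C(C)=C/C=C/C(C)=C/C=C/C=C(C)/C=C/C=C(C)/C=C/C2=C(C)C[C@@H](OS(=O)(=O)[O-])[C@H](O)C2(C)C)C(C)(C)[C@@H](O)[C@H](O)C1.[Na+] | intermediate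
19 | (2R,3R,2′R,3′R)-β,β-carotene-2,3,2′,3′-tetrol 3-(hydrogen sulfate) | CC1=C(/C=C/C(C)=C/C=C/C(C)=C/C=C/C=C(C)/C=C/C=C(C)/C=C/C2=C(C)C[C@@H](OS(=O)(=O)O)[C@H](O)C2(C)C)C(C)(C)[C@@H](O)[C@H](O)C1 | target

**Totals**
Total step count: 15. Longest linear sequence: 15 steps (1 → 19; compound 14 is used twice, 4 and 15 are purchased).

**Steps most likely to fail**

Step 3. The aldol stage may give poor facial control (Felkin–Anh attack competing with chelation, which would lead to the cis-diol series), or the oxirane may be degraded by the Lewis acid before ring closure. The fallback makes the two bonds in separate, known operations and sets out from 1 and 4. Compound 1 is oxidised with MnO2 to 3-methylbut-2-enal F1. A Ti(OiPr)4/BINOL-catalysed enantioselective vinylogous Mukaiyama aldol reaction of F1 with 4, with the ligand enantiomer chosen to deliver the (5R)-alcohol, gives methyl (5R)-5-hydroxy-7-methyl-3-oxooct-6-enoate F2. Hydroxyl-directed epoxidation with mCPBA (NaHCO3, CH2Cl2, 0 °C), in which allylic 1,3-strain from the cis-methyl group enforces the threo product, gives methyl (5R)-5-[(2S)-3,3-dimethyloxiran-2-yl]-5-hydroxy-3-oxopentanoate F3. SnCl4 in CH2Cl2 at 0 °C then closes the ring by the known epoxide-opening cyclization of epoxy β-keto esters, and the route is rejoined at 6.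

Step 13. Sulfation may not discriminate well enough between the 3- and 2-hydroxyls, or may run on to the bis-sulfate. The fallback fixes the site with protecting groups and sets out from 16. A bulky silyl chloride (TBSCl, imidazole, DMF, 0 °C) takes only the unhindered 3-hydroxyl and gives the 3-O-tert-butyldimethylsilyl ether F4. Forcing acetylation (Ac2O, DMAP, pyridine) gives the 2-O-acetyl-3-O-silyl compound F5. Buffered fluoride (Bu4NF/AcOH, THF, 0 °C, no acyl migration) frees the 3-hydroxyl and gives the 2-O-acetate F6. SO3·pyridine followed by NaHCO3 gives the sodium 3-sulfate 2-acetate F7. Under the step 14 conditions with 14 and excess NaOMe/MeOH, F7 undergoes the Wittig reaction and loses the acetate by methanolysis, which rejoins the route at 18.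

Step 14. The anionic C25 sulfate may react sluggishly with the ylide (poor solubility) or the polyene aldehyde may be lost under the basic coupling conditions. The fallback reverses the order of events and sets out from 16 and 14. The Wittig reaction (NaOMe, MeOH/CH2Cl2, then thermal Z→E isomerisation) gives (2R,3R,2′R,3′R)-β,β-carotene-2,3,2′,3′-tetrol F8, whose two 3-hydroxyls are equivalent by symmetry. Sulfation with one equivalent of SO3·pyridine, separation of the monosulfate from recovered F8 and from bis-sulfate, and NaHCO3 exchange rejoin the route at 18.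

**Further compounds**
F1 | step 3 | 3-methylbut-2-enal | CC(C)=CC=O
F2 | step 3 | methyl (5R)-5-hydroxy-7-methyl-3-oxooct-6-enoate | COC(=O)CC(=O)C[C@@H](O)C=C(C)C
F3 | step 3 | methyl (5R)-5-[(2S)-3,3-dimethyloxiran-2-yl]-5-hydroxy-3-oxopentanoate | COC(=O)CC(=O)C[C@@H](O)[C@@H]1OC1(C)C
F4 | step 13 | (2R,3R)-3-(tert-butyldimethylsilyloxy)-2-hydroxy-12′-apo-β-caroten-12′-al | CC1=C(/C=C/C(C)=C/C=C/C(C)=C/C=C/C=C(C)/C=O)C(C)(C)[C@@H](O)[C@H](O[Si](C)(C)C(C)(C)C)C1
F5 | step 13 | (2R,3R)-2-acetoxy-3-(tert-butyldimethylsilyloxy)-12′-apo-β-caroten-12′-al | CC1=C(/C=C/C(C)=C/C=C/C(C)=C/C=C/C=C(C)/C=O)C(C)(C)[C@@H](OC(C)=O)[C@H](O[Si](C)(C)C(C)(C)C)C1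
F6 | step 13 | (2R,3R)-2-acetoxy-3-hydroxy-12′-apo-β-caroten-12′-al | CC1=C(/C=C/C(C)=C/C=C/C(C)=C/C=C/C=C(C)/C=O)C(C)(C)[C@@H](OC(C)=O)[C@H](O)C1
F7 | step 13 | sodium (2R,3R)-2-acetoxy-12′-oxo-12′-apo-β-caroten-3-yl sulfate | CC1=C(/C=C/C(C)=C/C=C/C(C)=C/C=C/C=C(C)/C=O)C(C)(C)[C@@H](OC(C)=O)[C@H](OS(=O)(=O)[O-])C1.[Na+]
F8 | step 14 | (2R,3R,2′R,3′R)-β,β-carotene-2,3,2′,3′-tetrol | CC1=C(/C=C/C(C)=C/C=C/C(C)=C/C=C/C=C(C)/C=C/C=C(C)/C=C/C2=C(C)C[C@@H](O)[C@H](O)C2(C)C)C(C)(C)[C@@H](O)[C@H](O)C1
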